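**Remark (reading of the target):** germacrane-type numbering is used (C1 furanone C=O, C2=C3, C4=C5, C6 lactone O–CH, C7, C8 angelate O–CH, C9, C10 quaternary ether carbon, C11 spiro carbon, C12 lactone C=O, C13 the ring CH2 next to C11 that derives from an exocyclic methylene). The SMILES is read as the (6S,7R,8R,10R,11S) isomer with a 6,7-cis-fused lactone, a (4Z) olefin and the 4-methylpent-3-enyl group on the cyclohexene carbon 1,3 to C11.

## Retrosynthetic overview

1. The spiro-cyclohexene shares only C11 with the γ-lactone (O–C6–C7–C11–C12) and has its C=C β,γ to C11, so its C11–CH2 and C13–CH2 bonds form a [4+2] retron: exocyclic C11=C13 methylene lactone (C20 half) plus a 3-alkyl-2-silyloxybuta-1,3-diene (C10 half). The silyloxy group is a traceless regiocontrol element (OSiEt3 → OTf → H), needed because the side chain must sit 1,3 and not 1,4 to C11.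
2. The dienophile comes from angeloylation at O8, ring-closing metathesis of C4=C5 (C6-vinyl plus furanone isopropenyl), and a Barbier 2-(methoxycarbonyl)allylation of acrolein that sets C6/C7 and the cis-lactone under control of C8.
3. The allyl bromide comes from a furanone aldehyde (C8 by proline α-aminoxylation); the furanone comes from (R)-linalool (C1, C7–C10, C14) and 2-methylbut-1-en-3-yne (C2–C4, C15).
4. The diene comes from ethyl acetoacetate and 5-bromo-2-methylpent-2-ene.
5. Ring order: furanone (step 5) → γ-lactone (step 12) → ten-membered carbocycle (step 13) → spiro-cyclohexene (step 19).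

Key step: step 19

## Route

Step 1
Reactants: 1 (R)-(−)-linalool
Product: 3 (2R)-2-ethenyl-5-methoxy-2-methyloxolane (mixture of C5 anomers), via lactol 2 (not isolated)
Conditions: O3 (1.0 equiv), CH2Cl2/MeOH, −78 °C; Me2S; then PPTS (cat.), MeOH, rt
Reagents that add atoms: methanol (CO)
Why: Chemoselective ozonolysis cleaves the electron-rich trisubstituted olefin much faster than the vinyl group, the γ-hydroxy aldehyde closes to the lactol, and acid-catalysed acetalisation masks both the future C7 aldehyde and the C10 oxygen without touching the linalool stereocentre.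

Step 2
Reactants: 3 (2R)-2-ethenyl-5-methoxy-2-methyloxolane
Product: 4 (2R)-5-methoxy-2-methyloxolane-2-carbaldehyde
Conditions: O3, CH2Cl2, −78 °C; PPh3
Reagents that add atoms: ozone ([O-][O+]=O)
Why: Ozonolysis with reductive work-up turns the remaining vinyl group into the aldehyde that becomes C1, and the quaternary α-carbon cannot epimerise.

Step 3
Reactants: 4 (2R)-5-methoxy-2-methyloxolane-2-carbaldehyde; 5 2-methylbut-1-en-3-yne
Product: 7 1-[(2R)-5-methoxy-2-methyloxolan-2-yl]-4-methylpent-4-en-2-yn-1-ol (carbinol epimers), via lithium acetylide 6 (not isolated)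
Conditions: 5, n-BuLi, THF, −78 °C; then 4; H2O quench
Reagents that add atoms: none
Why: 1,2-Addition of a lithium acetylide to an aldehyde, whose new carbinol centre is formed as a mixture that is erased by the oxidation in step 4.

Step 4
Reactants: 7 1-[(2R)-5-methoxy-2-methyloxolan-2-yl]-4-methylpent-4-en-2-yn-1-ol
Product: 8 1-[(2R)-5-methoxy-2-methyloxolan-2-yl]-4-methylpent-4-en-2-yn-1-one
Conditions: Dess–Martin periodinane, pyridine, CH2Cl2, 0 °C → rt
Reagents that add atoms: none
Why: Dess–Martin oxidation of a propargylic alcohol to the ynone under buffered conditions that keep the methyl acetal intact.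

Step 5
Reactants: 8 1-[(2R)-5-methoxy-2-methyloxolan-2-yl]-4-methylpent-4-en-2-yn-1-one
Product: 11 3-[(2R)-2-methyl-3-oxo-5-(prop-1-en-2-yl)-2,3-dihydrofuran-2-yl]propanal, via enaminone acetal 9 (not isolated), via enaminone lactol 10 (not isolated)
Conditions: Et2NH, EtOH, rt; then 1 M aq. HCl, THF, rt
Reagents that add atoms: water (O)
Why: Aza-Michael addition of the amine gives an enaminone, and aqueous acid then hydrolyses the acetal so that the released tertiary C10 hydroxyl adds to C3 of the protonated enaminone and expels the amine, which is the classical 3(2H)-furanone synthesis from α'-hydroxy ynones and also frees the C7 aldehyde.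

Step 6
Reactants: 11 3-[(2R)-2-methyl-3-oxo-5-(prop-1-en-2-yl)-2,3-dihydrofuran-2-yl]propanal
Product: 13 (2R)-2-[(2R)-3-hydroxy-2-(N-phenylaminooxy)propyl]-2-methyl-5-(prop-1-en-2-yl)furan-3(2H)-one, via aminoxy aldehyde 12 (not isolated)
Conditions: PhNO (slow addition), L-proline (20 mol %), CHCl3, 4 °C; then NaBH4, EtOH, 0 °C
Reagents that add atoms: nitrosobenzene (O=Nc1ccccc1)
Why: Proline enamine catalysis (α-aminoxylation) delivers oxygen to the enamine face directed by the carboxylic acid, which for linear aldehydes with L-proline gives the (R)-α-oxygenated centre (C8), and immediate borohydride reduction of the aldehyde prevents epimerisation.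

Step 7
Reactants: 13 (2R)-2-[(2R)-3-hydroxy-2-(N-phenylaminooxy)propyl]-2-methyl-5-(prop-1-en-2-yl)furan-3(2H)-one
Product: 14 (2R)-2-[(2R)-2,3-dihydroxypropyl]-2-methyl-5-(prop-1-en-2-yl)furan-3(2H)-one
Conditions: CuSO4·5H2O (30 mol %), MeOH, 0 °C → rt
Reagents that add atoms: none
Why: CuSO4-catalysed N–O cleavage is the standard unmasking of α-aminoxylation products and should leave the dienone and the C8 configuration untouched.

Step 8
Reactants: 14 (2R)-2-[(2R)-2,3-dihydroxypropyl]-2-methyl-5-(prop-1-en-2-yl)furan-3(2H)-one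
Product: 15 (2R)-2-[(2R)-2,3-bis(triethylsilyloxy)propyl]-2-methyl-5-(prop-1-en-2-yl)furan-3(2H)-one
Conditions: Et3SiCl, imidazole, DMF, 0 °C → rt
Reagents that add atoms: chlorotriethylsilane (CC[Si](Cl)(CC)CC)
Why: Exhaustive silylation of the 1,2-diol with a silyl chloride and imidazole.

Step 9
Reactants: 15 (2R)-2-[(2R)-2,3-bis(triethylsilyloxy)propyl]-2-methyl-5-(prop-1-en-2-yl)furan-3(2H)-one
Product: 16 (2R)-3-[(2R)-2-methyl-3-oxo-5-(prop-1-en-2-yl)-2,3-dihydrofuran-2-yl]-2-(triethylsilyloxy)propanal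
Conditions: (COCl)2, DMSO, CH2Cl2, −78 → −40 °C; Et3N
Reagents that add atoms: none
Why: Under Swern conditions a primary triethylsilyl ether is desilylated and oxidised directly to the aldehyde while the more hindered secondary silyl ether at C8 survives, which gives the α-silyloxy aldehyde without a separate deprotection.

Step 10
Reactants: 16 (2R)-3-[(2R)-2-methyl-3-oxo-5-(prop-1-en-2-yl)-2,3-dihydrofuran-2-yl]-2-(triethylsilyloxy)propanal; 17 methyl propiolate
Product: 19 methyl (4R)-3-hydroxy-2-methylidene-5-[(2R)-2-methyl-3-oxo-5-(prop-1-en-2-yl)-2,3-dihydrofuran-2-yl]-4-(triethylsilyloxy)pentanoate (C3 epimers), via vinylalane 18 (not isolated)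
Conditions: 17, i-Bu2AlH, N-methylmorpholine N-oxide, THF, 0 °C; then 16, 0 °C → rt
Reagents that add atoms: none
Why: Vinylalumination (hydroalumination of the propiolate, then addition of the α-ester vinylalane to the aldehyde) gives the Morita–Baylis–Hillman-type adduct without amine base, so C8 should not epimerise, and the new carbinol centre is inconsequential because it becomes sp2 in step 11.

Step 11
Reactants: 19 methyl (4R)-3-hydroxy-2-methylidene-5-[(2R)-2-methyl-3-oxo-5-(prop-1-en-2-yl)-2,3-dihydrofuran-2-yl]-4-(triethylsilyloxy)pentanoate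
Product: 20 methyl (2Z,4R)-2-(bromomethyl)-5-[(2R)-2-methyl-3-oxo-5-(prop-1-en-2-yl)-2,3-dihydrofuran-2-yl]-4-(triethylsilyloxy)pent-2-enoate
Conditions: N-bromosuccinimide, Me2S, CH2Cl2, 0 °C → rt
Reagents that add atoms: N-bromosuccinimide (O=C1CCC(=O)N1Br)
Why: Corey–Kim-type bromination of a Morita–Baylis–Hillman alcohol proceeds with allylic transposition (SN2') to the thermodynamically preferred primary (Z)-2-(bromomethyl)enoate.

Step 12
Reactants: 20 methyl (2Z,4R)-2-(bromomethyl)-5-[(2R)-2-methyl-3-oxo-5-(prop-1-en-2-yl)-2,3-dihydrofuran-2-yl]-4-(triethylsilyloxy)pent-2-enoate; 21 acrolein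
Product: 24 (4S,5S)-5-ethenyl-3-methylidene-4-{(1R)-2-[(2R)-2-methyl-3-oxo-5-(prop-1-en-2-yl)-2,3-dihydrofuran-2-yl]-1-(triethylsilyloxy)ethyl}oxolan-2-one, via allylzinc bromide 22 (not isolated), via hydroxy ester 23 (not isolated)
Conditions: Zn dust, 21 (excess), THF/sat. aq. NH4Cl, 0 °C → rt; then PPTS (cat.), toluene, 60 °C
Reagents that add atoms: none
Why: In this Barbier-type 2-(alkoxycarbonyl)allylation the allylzinc should add to acrolein through a six-membered chair transition state with the γ-substituent axial (syn adduct, hence the 6,7-cis lactone after lactonisation of the C6 hydroxyl), while C8 should direct the face of C7 (C8–H eclipsing the enoate plane to avoid allylic 1,3-strain, aldehyde approaching anti to the C9 chain), and the silyl ether on O8 leaves only the 6,12-lactone open.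

Step 13
Reactants: 24 (4S,5S)-5-ethenyl-3-methylidene-4-{(1R)-2-[(2R)-2-methyl-3-oxo-5-(prop-1-en-2-yl)-2,3-dihydrofuran-2-yl]-1-(triethylsilyloxy)ethyl}oxolan-2-one
Product: 25 (2Z,4S,8S,9R,11R)-2,11-dimethyl-7-methylidene-9-(triethylsilyloxy)-5,14-dioxatricyclo[9.2.1.0^{4,8}]tetradeca-1(13),2-diene-6,12-dione
Conditions: second-generation Hoveyda–Grubbs catalyst [RuCl2(H2IMes)(=CH-C6H4-2-O-i-Pr)] (15 mol %, in portions), toluene (1 mM), 100 °C
Reagents that add atoms: none
Why: Ring-closing metathesis between the C6 vinyl group and the furanone isopropenyl group, which the cis-lactone holds on the same face, closes the ten-membered carbocycle with a trisubstituted C4=C5 bond that can only be Z in this oxygen-bridged ring, a closure with close precedent for 5-isopropenyl-3(2H)-furanones, while the hindered electron-poor exocyclic methylene is a poor metathesis partner.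

Step 14
Reactants: 25 (2Z,4S,8S,9R,11R)-2,11-dimethyl-7-methylidene-9-(triethylsilyloxy)-5,14-dioxatricyclo[9.2.1.0^{4,8}]tetradeca-1(13),2-diene-6,12-dione
Product: 26 (2Z,4S,8R,9R,11R)-9-hydroxy-2,11-dimethyl-7-methylidene-5,14-dioxatricyclo[9.2.1.0^{4,8}]tetradeca-1(13),2-diene-6,12-dione
Conditions: HF·pyridine, pyridine, THF, 0 °C
Reagents that add atoms: none
Why: Buffered fluoride cleavage of the secondary triethylsilyl ether under weakly acidic conditions that should avoid translactonisation to the 8,12-olide.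

Step 15
Reactants: 26 (2Z,4S,8R,9R,11R)-9-hydroxy-2,11-dimethyl-7-methylidene-5,14-dioxatricyclo[9.2.1.0^{4,8}]tetradeca-1(13),2-diene-6,12-dione; 27 angelic acid
Product: 29 (2Z,4S,8R,9R,11R)-2,11-dimethyl-7-methylidene-6,12-dioxo-5,14-dioxatricyclo[9.2.1.0^{4,8}]tetradeca-1(13),2-dien-9-yl (2Z)-2-methylbut-2-enoate, via mixed anhydride 28 (not isolated)
Conditions: 27, 2,4,6-trichlorobenzoyl chloride, Et3N, toluene, rt; then 26, 75 °C
Reagents that add atoms: none
Why: Yamaguchi-type mixed-anhydride esterification without a nucleophilic amine catalyst should transfer the angeloyl group without Z-to-E isomerisation to the tiglate, and C8 keeps its configuration because its C–O bond is not broken.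

Step 16
Reactants: 30 ethyl acetoacetate; 31 5-bromo-2-methylpent-2-ene
Product: 32 ethyl 2-acetyl-6-methylhept-5-enoate (racemic)
Conditions: NaOEt, NaI (cat.), EtOH, reflux
Reagents that add atoms: none
Why: Classical acetoacetic ester alkylation with a primary bromide.

Step 17
Reactants: 32 ethyl 2-acetyl-6-methylhept-5-enoate
Product: 35 7-methyl-3-methylideneoct-6-en-2-one, via keto acid 33 (not isolated), via Mannich base 34 (not isolated)
Conditions: KOH, H2O, rt; HCl to pH 4; then 37% aq. HCHO, Et2NH, 0 → 40 °C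
Reagents that add atoms: formaldehyde (C=O)
Why: Saponification followed by decarboxylative Mannich methylenation (iminium addition at the doubly activated carbon, then loss of CO2 and amine) gives the α-methylene ketone regiospecifically.

Step 18
Reactants: 35 7-methyl-3-methylideneoct-6-en-2-one
Product: 36 triethyl[(7-methyl-3-methylideneocta-1,6-dien-2-yl)oxy]silane
Conditions: Et3SiOTf, Et3N, CH2Cl2, 0 °C
Reagents that add atoms: triethylsilyl trifluoromethanesulfonate (CC[Si](CC)(CC)OS(=O)(=O)C(F)(F)F)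
Why: Soft enolisation of the methyl ketone, whose methyl group carries the only α-hydrogens, with a silyl triflate and amine base gives the 2-silyloxy-1,3-diene.

Step 19
Reactants: 29 (2Z,4S,8R,9R,11R)-2,11-dimethyl-7-methylidene-6,12-dioxo-5,14-dioxatricyclo[9.2.1.0^{4,8}]tetradeca-1(13),2-dien-9-yl (2Z)-2-methylbut-2-enoate; 36 triethyl[(7-methyl-3-methylideneocta-1,6-dien-2-yl)oxy]silane
Product: 37 (6S,7R,8R,10R,11S)-spiro adduct of 29 carrying at C11 the 3-(4-methylpent-3-en-1-yl)-4-(triethylsilyloxy)cyclohex-3-ene ring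
Conditions: 36 (3 equiv), BHT (cat.), toluene, 110 °C, sealed tube
Reagents that add atoms: none
Why: A thermal, concerted but asynchronous normal-electron-demand Diels–Alder reaction between the exocyclic C11=C13 methylene of the α-methylene-γ-butyrolactone and the 2-silyloxydiene, the closest known reaction type being the cycloaddition of α-methylene lactones with 2-silyloxy-1,3-dienes to spiro lactones. The cyclohexene is closed by intermolecular [4+2] cycloaddition that forms the C13–CH2 and C11–CH2 bonds in one operation and joins the C20 and C10 halves. The enol ether terminus, the most nucleophilic diene carbon, should bond to the electrophilic β-carbon C13, so the silyloxy carbon ends up 1,4 and the side-chain carbon 1,3 to C11, the opposite of what the unsubstituted triene would prefer, because the stronger silyloxy donor overrides the alkyl group. The only new stereocentre, spiro C11, should be set by approach of the diene to the convex face of the cis-fused lactone (the face of H6 and H7), anti to the macrocycle and the C8 angelate, which places the new C11–CH2 bond cis to H7 (11S). Chemoselectivity rests on C11=C13 being the only unhindered 1,1-disubstituted electron-poor olefin, whereas the angelate, C2=C3 and C4=C5 are trisubstituted or donor-substituted. No endo/exo question arises because both diene termini are unsubstituted.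

Step 20
Reactants: 37 (6S,7R,8R,10R,11S)-spiro adduct with the 4-(triethylsilyloxy)cyclohex-3-ene ring
Product: 39 (6S,7R,8R,10R,11S)-spiro lactone with the 3-(4-methylpent-3-en-1-yl)-4-(trifluoromethanesulfonyloxy)cyclohex-3-ene ring, via caesium enolate 38 (not isolated)
Conditions: CsF, PhNTf2, DME, rt
Reagents that add atoms: N-phenylbis(trifluoromethanesulfonimide) (O=S(=O)(N(c1ccccc1)S(=O)(=O)C(F)(F)F)C(F)(F)F)
Why: Fluoride cleaves the silyl enol ether to the regiodefined enolate, which N-phenyltriflimide sulfonylates on oxygen in situ, the known regiospecific conversion of silyl enol ethers into enol triflates, so the double bond stays where the cycloaddition put it.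

Step 21
Reactants: 39 (6S,7R,8R,10R,11S)-spiro lactone enol triflate
Product: 40 CNP0226905.2, the (6S,7R,8R,10R,11S)-8-O-angeloyl spiro lactone with the 3-(4-methylpent-3-en-1-yl)cyclohex-3-ene ring
Conditions: Pd(OAc)2 (5 mol %), PPh3 (10 mol %), HCO2H, n-Bu3N, DMF, 60 °C
Reagents that add atoms: none
Why: Palladium-catalysed formate reduction of the enol triflate (oxidative addition to zerovalent palladium, formate exchange, decarboxylation, reductive elimination) replaces the triflate by hydrogen without moving the double bond, and oxidative addition to the vinyl triflate should be much faster than ionisation of the hindered trisubstituted allylic lactone at C6.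

## Compound list

1 | (R)-(−)-linalool, (3R)-3,7-dimethylocta-1,6-dien-3-ol | CC(C)=CCC[C@@](C)(O)C=C | starting material
2 | (5R)-5-ethenyl-5-methyloxolan-2-ol (lactol) | OC1CC[C@](C)(C=C)O1 | intermediate
3 | (2R)-2-ethenyl-5-methoxy-2-methyloxolane | COC1CC[C@](C)(C=C)O1 | intermediate
4 | (2R)-5-methoxy-2-methyloxolane-2-carbaldehyde | COC1CC[C@](C)(C=O)O1 | intermediate
5 | 2-methylbut-1-en-3-yne | C#CC(C)=C | starting material
6 | lithium 3-methylbut-3-en-1-yn-1-ide | [Li]C#CC(C)=C | intermediate
7 | 1-[(2R)-5-methoxy-2-methyloxolan-2-yl]-4-methylpent-4-en-2-yn-1-ol | COC1CC[C@](C)(C(O)C#CC(C)=C)O1 | intermediate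
8 | 1-[(2R)-5-methoxy-2-methyloxolan-2-yl]-4-methylpent-4-en-2-yn-1-one | COC1CC[C@](C)(C(=O)C#CC(C)=C)O1 | intermediate
9 | 3-(diethylamino)-1-[(2R)-5-methoxy-2-methyloxolan-2-yl]-4-methylpenta-2,4-dien-1-one | COC1CC[C@](C)(C(=O)C=C(N(CC)CC)C(C)=C)O1 | intermediate
10 | 3-(diethylamino)-1-[(2R)-5-hydroxy-2-methyloxolan-2-yl]-4-methylpenta-2,4-dien-1-one (lactol, in equilibrium with the open hydroxy aldehyde) | OC1CC[C@](C)(C(=O)C=C(N(CC)CC)C(C)=C)O1 | intermediate
11 | 3-[(2R)-2-methyl-3-oxo-5-(prop-1-en-2-yl)-2,3-dihydrofuran-2-yl]propanal | O=CCC[C@@]1(C)OC(=CC1=O)C(C)=C | intermediate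
12 | (2R)-3-[(2R)-2-methyl-3-oxo-5-(prop-1-en-2-yl)-2,3-dihydrofuran-2-yl]-2-(N-phenylaminooxy)propanal | O=C[C@H](ONc1ccccc1)C[C@@]1(C)OC(=CC1=O)C(C)=C | intermediate
13 | (2R)-2-[(2R)-3-hydroxy-2-(N-phenylaminooxy)propyl]-2-methyl-5-(prop-1-en-2-yl)furan-3(2H)-one | OC[C@H](ONc1ccccc1)C[C@@]1(C)OC(=CC1=O)C(C)=C | intermediate
14 | (2R)-2-[(2R)-2,3-dihydroxypropyl]-2-methyl-5-(prop-1-en-2-yl)furan-3(2H)-one | OC[C@H](O)C[C@@]1(C)OC(=CC1=O)C(C)=C | intermediate
15 | (2R)-2-[(2R)-2,3-bis(triethylsilyloxy)propyl]-2-methyl-5-(prop-1-en-2-yl)furan-3(2H)-one | CC[Si](CC)(CC)OC[C@H](O[Si](CC)(CC)CC)C[C@@]1(C)OC(=CC1=O)C(C)=C | intermediate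
16 | (2R)-3-[(2R)-2-methyl-3-oxo-5-(prop-1-en-2-yl)-2,3-dihydrofuran-2-yl]-2-(triethylsilyloxy)propanal | O=C[C@H](O[Si](CC)(CC)CC)C[C@@]1(C)OC(=CC1=O)C(C)=C | intermediate
17 | methyl propiolate | C#CC(=O)OC | starting material
18 | methyl 2-(diisobutylalumanyl)prop-2-enoate | C=C(C(=O)OC)[Al](CC(C)C)CC(C)C | intermediate
19 | methyl (4R)-3-hydroxy-2-methylidene-5-[(2R)-2-methyl-3-oxo-5-(prop-1-en-2-yl)-2,3-dihydrofuran-2-yl]-4-(triethylsilyloxy)pentanoate (C3 epimers) | C=C(C(=O)OC)C(O)[C@H](O[Si](CC)(CC)CC)C[C@@]1(C)OC(=CC1=O)C(C)=C | intermediate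
20 | methyl (2Z,4R)-2-(bromomethyl)-5-[(2R)-2-methyl-3-oxo-5-(prop-1-en-2-yl)-2,3-dihydrofuran-2-yl]-4-(triethylsilyloxy)pent-2-enoate | COC(=O)/C(CBr)=C/[C@H](O[Si](CC)(CC)CC)C[C@@]1(C)OC(=CC1=O)C(C)=C | intermediate
21 | acrolein | C=CC=O | starting material
22 | allylzinc bromide derived from 20 | COC(=O)C(C[Zn]Br)=C[C@H](O[Si](CC)(CC)CC)C[C@@]1(C)OC(=CC1=O)C(C)=C | intermediate
23 | methyl (3S,4S)-4-hydroxy-2-methylidene-3-{(1R)-2-[(2R)-2-methyl-3-oxo-5-(prop-1-en-2-yl)-2,3-dihydrofuran-2-yl]-1-(triethylsilyloxy)ethyl}hex-5-enoate | C=C[C@H](O)[C@H](C(=C)C(=O)OC)[C@H](O[Si](CC)(CC)CC)C[C@@]1(C)OC(=CC1=O)C(C)=C | intermediate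
24 | (4S,5S)-5-ethenyl-3-methylidene-4-{(1R)-2-[(2R)-2-methyl-3-oxo-5-(prop-1-en-2-yl)-2,3-dihydrofuran-2-yl]-1-(triethylsilyloxy)ethyl}oxolan-2-one | C=C[C@@H]1OC(=O)C(=C)[C@@H]1[C@H](O[Si](CC)(CC)CC)C[C@@]2(C)OC(=CC2=O)C(C)=C | intermediate
25 | (2Z,4S,8S,9R,11R)-2,11-dimethyl-7-methylidene-9-(triethylsilyloxy)-5,14-dioxatricyclo[9.2.1.0^{4,8}]tetradeca-1(13),2-diene-6,12-dione | CC[Si](CC)(CC)O[C@@H]1C[C@@]2(C)OC(=CC2=O)/C(C)=C\[C@@H]2OC(=O)C(=C)[C@@H]21 | intermediate
26 | (2Z,4S,8R,9R,11R)-9-hydroxy-2,11-dimethyl-7-methylidene-5,14-dioxatricyclo[9.2.1.0^{4,8}]tetradeca-1(13),2-diene-6,12-dione | O[C@@H]1C[C@@]2(C)OC(=CC2=O)/C(C)=C\[C@@H]2OC(=O)C(=C)[C@@H]21 | intermediate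
27 | angelic acid, (2Z)-2-methylbut-2-enoic acid | C/C=C(/C)C(=O)O | starting material
28 | angelic 2,4,6-trichlorobenzoic anhydride | C/C=C(/C)C(=O)OC(=O)c1c(Cl)cc(Cl)cc1Cl | intermediate
29 | (2Z,4S,8R,9R,11R)-2,11-dimethyl-7-methylidene-6,12-dioxo-5,14-dioxatricyclo[9.2.1.0^{4,8}]tetradeca-1(13),2-dien-9-yl (2Z)-2-methylbut-2-enoate | C/C=C(/C)C(=O)O[C@@H]1C[C@@]2(C)OC(=CC2=O)/C(C)=C\[C@@H]2OC(=O)C(=C)[C@@H]21 | intermediate
30 | ethyl acetoacetate | CCOC(=O)CC(C)=O | starting material
31 | 5-bromo-2-methylpent-2-ene | CC(C)=CCCBr | starting material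
32 | ethyl 2-acetyl-6-methylhept-5-enoate (racemic) | CCOC(=O)C(CCC=C(C)C)C(C)=O | intermediate
33 | 2-acetyl-6-methylhept-5-enoic acid | OC(=O)C(CCC=C(C)C)C(C)=O | intermediate
34 | 2-acetyl-2-[(diethylamino)methyl]-6-methylhept-5-enoic acid | OC(=O)C(CCC=C(C)C)(CN(CC)CC)C(C)=O | intermediate
35 | 7-methyl-3-methylideneoct-6-en-2-one | CC(=O)C(=C)CCC=C(C)C | intermediate
36 | triethyl[(7-methyl-3-methylideneocta-1,6-dien-2-yl)oxy]silane | C=C(O[Si](CC)(CC)CC)C(=C)CCC=C(C)C | intermediate
37 | (6S,7R,8R,10R,11S)-8-O-angeloyl spiro lactone with the 3-(4-methylpent-3-en-1-yl)-4-(triethylsilyloxy)cyclohex-3-ene ring at C11 | C/C=C(/C)C(=O)O[C@@H]1C[C@@]2(C)OC(=CC2=O)/C(C)=C\[C@@H]2OC(=O)[C@]3(CCC(O[Si](CC)(CC)CC)=C(CCC=C(C)C)C3)[C@@H]21 | intermediate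
38 | caesium enolate of the corresponding spiro cyclohexanone | C/C=C(/C)C(=O)O[C@@H]1C[C@@]2(C)OC(=CC2=O)/C(C)=C\[C@@H]2OC(=O)[C@]3(CCC([O-])=C(CCC=C(C)C)C3)[C@@H]21.[Cs+] | intermediate
39 | (6S,7R,8R,10R,11S)-8-O-angeloyl spiro lactone with the 3-(4-methylpent-3-en-1-yl)-4-(trifluoromethanesulfonyloxy)cyclohex-3-ene ring at C11 | C/C=C(/C)C(=O)O[C@@H]1C[C@@]2(C)OC(=CC2=O)/C(C)=C\[C@@H]2OC(=O)[C@]3(CCC(OS(=O)(=O)C(F)(F)F)=C(CCC=C(C)C)C3)[C@@H]21 | intermediate
40 | CNP0226905.2, (6S,7R,8R,10R,11S)-8-O-angeloyl spiro lactone with the 3-(4-methylpent-3-en-1-yl)cyclohex-3-ene ring at C11 | C/C=C(/C)C(=O)O[C@@H]1C[C@@]2(C)OC(=CC2=O)/C(C)=C\[C@@H]2OC(=O)[C@]3(CCC=C(CCC=C(C)C)C3)[C@@H]21 | target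

## Step count and risks

Total steps: 21. Longest linear sequence: 18 (steps 1–15 and 19–21).

**Step 19.** The cycloaddition may lose regiocontrol or facial selectivity, or the partners may polymerise or desilylate before the slow bimolecular reaction takes place. The fallback closes the same ring by metathesis; it sets out from 29 and comes back at 40.
- The dianion of 2-methylprop-2-en-1-ol (n-BuLi, TMEDA) would be alkylated with 1-bromo-3-methylbut-2-ene to give 6-methyl-2-methylidenehept-5-en-1-ol F1.
- CBr4/PPh3 would convert it into 2-(bromomethyl)-6-methylhepta-1,5-diene F2.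
- Conjugate addition of lithium diallylcuprate, (CH2=CHCH2)2CuLi, to C13 of 29, then alkylation of the lactone enolate with F2 (THF/HMPA, −78 → 0 °C) on the convex face, should give the C11-quaternary triene lactone F3.
- Ring-closing metathesis of its vinyl and 1,1-disubstituted olefins (second-generation Grubbs catalyst [RuCl2(PCy3)(H2IMes)(=CHPh)], CH2Cl2, 40 °C) should give 40 with the trisubstituted double bond already in place, without 37 and 39.

**Step 12.** The allylzinc may add with the wrong facial sense relative to C8, or may eliminate the C8 silyloxy group (1,4-elimination to a dienoate) before it is trapped. The fallback replaces the fluxional allylmetal under substrate control by a geometry-defined allylboron reagent under catalyst control; it sets out from 20 and comes back at 24.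
- Pd-catalysed borylation of 20 (Pd2(dba)3, B2pin2, toluene, 50 °C) should give the primary allylboronate, methyl 2-[(pinacolboryl)methyl]-4-(triethylsilyloxy)pent-2-enoate F4 (ester trans to C8), which cannot eliminate.
- Allylboration of acrolein 21 catalysed by a chiral BINOL-derived phosphoric acid (toluene, −30 °C) through a closed chair transition state should give hydroxy ester 23; the boronate geometry fixes the syn relationship and the catalyst enantiomer is chosen for the required face.
- PPTS then lactonises 23 to 24.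

**Step 13.** Ring closure may fail in favour of oligomerisation or cross-metathesis at the exocyclic methylene. The fallback takes the exocyclic olefin out of play during the metathesis; it sets out from 24 and comes back at 25.
- Conjugate addition of dimethylamine (Me2NH, THF, 0 °C) should give the 13-(dimethylamino) adduct F5.
- Metathesis of its camphorsulfonate salt (second-generation Hoveyda–Grubbs catalyst, toluene, 80 °C) should give the macrocyclic amine F6.
- Quaternisation with MeI (MeCN, rt) gives the trimethylammonium iodide F7, and aqueous NaHCO3 induces β-elimination back to the methylene lactone 25.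

Further compounds
F1 | step 19 | 6-methyl-2-methylidenehept-5-en-1-ol | C=C(CO)CCC=C(C)C
F2 | step 19 | 2-(bromomethyl)-6-methylhepta-1,5-diene | C=C(CBr)CCC=C(C)C
F3 | step 19 | C11-quaternary triene lactone (C11 bearing but-3-en-1-yl and 6-methyl-2-methylidenehept-5-en-1-yl) | C/C=C(/C)C(=O)O[C@@H]1C[C@@]2(C)OC(=CC2=O)/C(C)=C\[C@@H]2OC(=O)[C@@](CCC=C)(CC(=C)CCC=C(C)C)[C@@H]21
F4 | step 12 | methyl (4R)-5-[(2R)-2-methyl-3-oxo-5-(prop-1-en-2-yl)-2,3-dihydrofuran-2-yl]-2-[(4,4,5,5-tetramethyl-1,3,2-dioxaborolan-2-yl)methyl]-4-(triethylsilyloxy)pent-2-enoate (ester trans to C8) | COC(=O)/C(CB1OC(C)(C)C(C)(C)O1)=C/[C@H](O[Si](CC)(CC)CC)C[C@@]1(C)OC(=CC1=O)C(C)=C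
F5 | step 13 | dimethylamine adduct of 24 (3-[(dimethylamino)methyl] lactone, C11 epimers) | C=C[C@@H]1OC(=O)C(CN(C)C)[C@@H]1[C@H](O[Si](CC)(CC)CC)C[C@@]2(C)OC(=CC2=O)C(C)=C
F6 | step 13 | macrocyclic 13-(dimethylamino)-11,13-dihydro analogue of 25 | CC[Si](CC)(CC)O[C@@H]1C[C@@]2(C)OC(=CC2=O)/C(C)=C\[C@@H]2OC(=O)C(CN(C)C)[C@@H]21
F7 | step 13 | trimethylammonium iodide of F6 | CC[Si](CC)(CC)O[C@@H]1C[C@@]2(C)OC(=CC2=O)/C(C)=C\[C@@H]2OC(=O)C(C[N+](C)(C)C)[C@@H]21.[I-]
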